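Locants: tricyclo[5.4.0.0^2,8]undecane numbering of the target, kept for all intermediates (C1 cyclobutane CH beside the C11 ketone; C2 quaternary C–Me; C3–C5 the three C–O carbons; C6 CMe2; C7, C8 cyclobutane CH; C9 CHMe; C10 CH2).
Cuts: the C4 and C5 ester C–O bonds and C9–CH3, then the cyclobutane bond C1–C2. A cyclobutane CH (C1) alpha to the C11 ketone is the retron of a semipinacol shift of C2 from C11 to C1 in a norbornen-11-ol with an endo leaving group on C1; this contracts the eight-membered ring C11–C1–C7–C6–C5–C4–C3–C2 to the seven-membered ring C1–C7.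
Further cuts: C11–C1 and C8–C7 (intramolecular Diels–Alder), C2–CH3, C2–C3 (aldol), C4–C5 (glycolate aldol).
Forward: the chain C3–C7 with its alkenylboronate is joined to cyclopentenone (C2, C8–C11); the cycloaddition closes the norbornene and the seven-membered ring C2–C8; the ring contraction then gives cyclobutane, cyclohexenone and the seven-membered ring C1–C7 together; methyl cuprate and the two esters follow.
Stereochemistry: C4/C5 from the (R)-oxazolidinone glycolate aldol, C3 by Felkin addition, C2 by methylation of the chelated aldol dianion, C1/C7/C8/C11 by tether and (E)-alkene geometry in the cycloaddition, inversion at C1 with retention at C2 in the shift, C9 by cuprate attack anti to the C2 bridge; the acyl stereocentre and the Z-alkene are bought in.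

Key step: step 15

Step 1
Reactants: 1 2,2-dimethylbut-3-ynoic acid
Product: 2 2,2-dimethylbut-3-yn-1-ol
Conditions: LiAlH4, Et2O, 0 °C to rt; Fieser work-up
Reagents that add atoms: none
Why: LiAlH4 reduction of the carboxylic acid to the primary alcohol, the terminal alkyne being inert.

Step 2
Reactants: 2 2,2-dimethylbut-3-yn-1-ol
Product: 3 2,2-dimethylbut-3-ynal
Conditions: Dess–Martin periodinane, CH2Cl2, 0 °C to rt; filtered solution used directly
Reagents that add atoms: none
Why: Dess–Martin oxidation of the neopentyl alcohol should stop at the non-enolisable aldehyde, which is volatile and is therefore not concentrated.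

Step 3
Reactants: 4 (R)-4-benzyloxazolidin-2-one; 5 2-(benzyloxy)acetyl chloride
Product: 6 (R)-4-benzyl-3-[2-(benzyloxy)acetyl]oxazolidin-2-one
Conditions: n-BuLi, THF, −78 °C; then 5, −78 to 0 °C
Reagents that add atoms: none
Why: N-acylation of the lithiated oxazolidinone with the acid chloride (loading of the Evans auxiliary).

Step 4
Reactants: 6 glycolyl imide; 3 2,2-dimethylbut-3-ynal
Product: 7 syn-aldol imide (2R,3S)
Conditions: Bu2BOTf, Et3N, CH2Cl2, −78 to 0 °C; 3, −78 to 0 °C; MeOH/pH 7 buffer/H2O2
Reagents that add atoms: none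
Why: Evans syn-glycolate aldol, in which the (Z)-boron enolate reacts through a Zimmerman–Traxler chair on the face away from the benzyl group of the (R)-auxiliary and should give the 2,3-syn (2R,3S) adduct, i.e. C4 and C5 of the target.

Step 5
Reactants: 7 syn-aldol imide
Product: 8 TES ether imide
Conditions: TESOTf, 2,6-lutidine, CH2Cl2, −78 to 0 °C
Reagents that add atoms: triethylsilyl trifluoromethanesulfonate, CC[Si](CC)(CC)OS(=O)(=O)C(F)(F)F
Why: Silyl ether protection of the hindered neopentyl C5 hydroxyl with the silyl triflate, chosen so that it can later be removed before the TBS group.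

Step 6
Reactants: 8 TES ether imide
Product: 9 (E)-alkenylboronate imide
Conditions: pinacolborane, Cy2BH (5 mol%), THF, rt to 40 °C
Reagents that add atoms: pinacolborane, [H]B1OC(C)(C)C(C)(C)O1
Why: Dialkylborane-catalysed syn-hydroboration of the terminal alkyne places boron on the terminal carbon and should give only the (E)-alkenylboronate, the geometry that later puts the C1 substituent endo.

Step 7
Reactants: 9 (E)-alkenylboronate imide
Product: 10 (2S,3S,5E)-alcohol
Conditions: LiBH4, MeOH (1 equiv), Et2O, 0 °C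
Reagents that add atoms: none
Why: Reductive cleavage of the N-acyloxazolidinone with LiBH4 gives the primary alcohol and returns the auxiliary, while boronate and silyl ether tolerate borohydride.

Step 8
Reactants: 10 (2S,3S,5E)-alcohol
Product: 11 (2R,3S,5E)-aldehyde
Conditions: Dess–Martin periodinane, pyridine, CH2Cl2, 0 °C to rt; used at once
Reagents that add atoms: none
Why: Buffered Dess–Martin oxidation gives the α-benzyloxy aldehyde without epimerisation and leaves the alkenylboronate intact.

Step 9
Reactants: 12 cyclopent-2-en-1-one; 11 (2R,3S,5E)-aldehyde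
Product: 13 aldol adduct (β-hydroxy enone, ring C-5 epimers)
Conditions: LDA, THF, −78 °C (12); then 11, −78 °C; AcOH quench
Reagents that add atoms: none
Why: Kinetic α′-deprotonation of cyclopentenone and aldol addition of the cross-conjugated lithium enolate to the α-alkoxy aldehyde should follow the Felkin–Anh (Cornforth) sense and give the 1,2-anti carbinol (C3); the ring-carbon configuration does not matter because it is enolised in step 10.

Step 10
Reactants: 13 aldol adduct
Product: 14 5-methyl β-hydroxy enone (quaternary C2)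
Conditions: LDA (2.5 equiv), THF/DMPU, −78 to −40 °C; MeI, −78 to −30 °C; AcOH quench
Reagents that add atoms: iodomethane, CI
Why: Fráter–Seebach-type alkylation, in which the lithium alkoxide–enolate dianion forms a six-membered chelate and iodomethane should attack the enolate face opposite the chain on the carbinol carbon; this sets C2 with methyl anti to the hydroxyl, the diastereomer that a direct aldol of the 5-methyl enolate would not give.

Step 11
Reactants: 14 5-methyl β-hydroxy enone
Product: 15 TBS ether enone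
Conditions: TBSOTf, 2,6-lutidine, CH2Cl2, −78 to 0 °C
Reagents that add atoms: tert-butyldimethylsilyl trifluoromethanesulfonate, CC(C)(C)[Si](C)(C)OS(=O)(=O)C(F)(F)F
Why: Silyl ether protection of the β-hydroxyl blocks retro-aldol cleavage and carries the future free C3–OH to the end.

Step 12
Reactants: 15 TBS ether enone
Product: 17 Diels–Alder adduct (norbornenyl boronate), via TMS dienol ether 16 (not isolated)
Conditions: TMSOTf, Et3N, Et2O, 0 °C; filter; toluene (0.005 M), BHT, 110 °C
Reagents that add atoms: trimethylsilyl trifluoromethanesulfonate, C[Si](C)(C)OS(=O)(=O)C(F)(F)F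
Why: Soft γ-enolisation (the only one possible beside the quaternary carbon) gives a 1-silyloxy-5,5-disubstituted cyclopentadiene that cannot undergo 1,5-H shift, and the intramolecular Diels–Alder reaction with the tethered (E)-alkenylboronate should close the seven-membered ring C2–C8 on the tether face with the boron-bearing carbon bonding to the silyloxy terminus (ortho rule, the CMe2-bearing carbon going to the unsubstituted terminus), giving exo tether and endo boron and fixing C1, C7, C8 and C11.

Step 13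
Reactants: 17 Diels–Alder adduct
Product: 19 bridgehead–endo 1,2-diol, via endo alcohol 18 (not isolated)
Conditions: 30% H2O2, 3 M NaOH, THF/MeOH, 0 °C to rt
Reagents that add atoms: hydrogen peroxide, OO
Why: Alkaline peroxide oxidation of the secondary alkylboronate proceeds with retention to the endo alcohol and the methanolic base then cleaves the labile tertiary TMS ether; β-elimination of the β-oxy boronate cannot occur because it would give a bridgehead alkene.

Step 14
Reactants: 19 bridgehead–endo 1,2-diol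
Product: 20 endo mesylate
Conditions: MsCl, Et3N, CH2Cl2, −20 to 0 °C
Reagents that add atoms: methanesulfonyl chloride, CS(=O)(=O)Cl
Why: Sulfonylation through sulfene is selective for the secondary hydroxyl, the tertiary bridgehead hydroxyl being unreactive.

Step 15
Reactants: 20 endo mesylate
Product: 21 tricyclic enone
Conditions: Et3Al (3 equiv), CH2Cl2, −78 to 0 °C; Rochelle salt work-up
Reagents that add atoms: none
Why: Proposed new method: Et3Al turns the bridgehead C11–OH into an aluminium alkoxide and pulls on the endo C1 mesylate, and the C2–C11 bond, the only ring bond antiperiplanar to the endo C1–O bond (about 160°, against about 60° for C10–C11), shifts from C11 to C1 while C11 becomes the ketone (semipinacol 1,2-shift driven by C=O formation and sulfonate loss, which should outweigh the roughly 15–20 kcal/mol of added strain). The closest known reaction type is the organoaluminium- or base-promoted semipinacol rearrangement of 2-sulfonyloxy alcohols, together with Tiffeneau–Demjanov contractions of 2-substituted cyclopentanols to acylcyclobutanes; applied to a norbornan-1-ol it runs the bornyl-to-pinyl Wagner–Meerwein shift uphill. No ring is closed end to end: the single shift contracts the ring C11–C1–C7–C6–C5–C4–C3–C2 (8) to the seven-membered ring C1–C7, turns the five-membered ring C2–C11–C1–C7–C8 into the cyclobutane C1–C2–C8–C7 by backside displacement at C1, and enlarges the ring C11–C10–C9–C8–C2 to the cyclohexenone. C1 is formed with inversion because C2 enters anti to the leaving group, the migrating C2 keeps its configuration, and C7 and C8 are spectators, so the cyclobutane configuration follows from the endo mesylate installed through the (E)-alkenylboronate in step 12. The step needs migration of C2 in preference to the vinylic C10 and to ionisation or elimination; the endo geometry aligns only C2, the cis C7–H and the bridgehead rule out E2, and the covalent Al–O bond supplies the push without freeing an alkoxide that could trigger retro-[4+2] cleavage.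

Step 16
Reactants: 21 tricyclic enone
Product: 22 9-methyl ketone
Conditions: Me2CuLi (from CuI and 2 MeLi), Et2O, −78 to −40 °C; AcOH quench
Reagents that add atoms: lithium dimethylcuprate, [Li+].C[Cu-]C
Why: Conjugate addition of the Gilman reagent to the bicyclo[3.1.1]heptenone should occur on the enone face capped by C7–H and anti to the C2 bridge with its methyl group, which gives the C9 configuration of the target.

Step 17
Reactants: 22 9-methyl ketone
Product: 23 C4 alcohol
Conditions: H2 (1 atm), 20% Pd(OH)2/C, EtOAc, rt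
Reagents that add atoms: none
Why: Hydrogenolysis of the benzyl ether over Pearlman's catalyst in ethyl acetate should free only C4–OH and leave the ketone and both silyl ethers untouched.

Step 18
Reactants: 23 C4 alcohol; 24 (R)-2-methylbutanoic acid
Product: 25 C4 (R)-2-methylbutanoate
Conditions: DCC, DMAP, CH2Cl2, 0 °C to rt
Reagents that add atoms: none
Why: Steglich esterification of the single free hydroxyl with the enantiopure acid, run cold to limit α-epimerisation of the acyl group.

Step 19
Reactants: 25 C4 (R)-2-methylbutanoate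
Product: 26 C5 alcohol
Conditions: HF·pyridine, pyridine, THF, 0 °C
Reagents that add atoms: none
Why: Selective desilylation, since buffered HF·pyridine should cleave the triethylsilyl ether well before the neopentyl TBS ether and the acidic medium does not promote acyl migration.

Step 20
Reactants: 26 C5 alcohol; 27 angelic acid
Product: 29 TBS-protected target, via mixed anhydride 28 (not isolated)
Conditions: 2,4,6-trichlorobenzoyl chloride, Et3N, toluene, rt; then 26, 80 °C
Reagents that add atoms: 2,4,6-trichlorobenzoyl chloride (atoms only in 28), O=C(Cl)c1c(Cl)cc(Cl)cc1Cl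
Why: Yamaguchi-type esterification through the mixed trichlorobenzoic anhydride without DMAP should acylate the hindered neopentyl alcohol while keeping the Z geometry of the angelate.

Step 21
Reactants: 29 TBS-protected target
Product: 30 CNP0206299.1
Conditions: HF·pyridine, THF/pyridine, 0 °C to rt
Reagents that add atoms: none
Why: Fluoride cleavage of the last silyl ether under weakly acidic conditions should free the C3 hydroxyl without ester migration or angelate isomerisation.

Compound list
1 | 2,2-dimethylbut-3-ynoic acid | C#CC(C)(C)C(=O)O | starting material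
2 | 2,2-dimethylbut-3-yn-1-ol | C#CC(C)(C)CO | intermediate
3 | 2,2-dimethylbut-3-ynal | C#CC(C)(C)C=O | intermediate
4 | (R)-4-benzyloxazolidin-2-one | O=C1N[C@H](Cc2ccccc2)CO1 | starting material
5 | 2-(benzyloxy)acetyl chloride | O=C(Cl)COCc1ccccc1 | starting material
6 | (R)-4-benzyl-3-[2-(benzyloxy)acetyl]oxazolidin-2-one | O=C(COCc1ccccc1)N1[C@H](Cc2ccccc2)COC1=O | intermediate
7 | (R)-4-benzyl-3-[(2R,3S)-2-(benzyloxy)-3-hydroxy-4,4-dimethylhex-5-ynoyl]oxazolidin-2-one | O=C([C@H](OCc1ccccc1)[C@@H](O)C(C)(C)C#C)N1[C@H](Cc2ccccc2)COC1=O | intermediate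
8 | (R)-4-benzyl-3-[(2R,3S)-2-(benzyloxy)-4,4-dimethyl-3-(triethylsilyloxy)hex-5-ynoyl]oxazolidin-2-one | O=C([C@H](OCc1ccccc1)[C@@H](O[Si](CC)(CC)CC)C(C)(C)C#C)N1[C@H](Cc2ccccc2)COC1=O | intermediate
9 | (R)-4-benzyl-3-[(2R,3S,5E)-2-(benzyloxy)-4,4-dimethyl-6-(4,4,5,5-tetramethyl-1,3,2-dioxaborolan-2-yl)-3-(triethylsilyloxy)hex-5-enoyl]oxazolidin-2-one | O=C([C@H](OCc1ccccc1)[C@@H](O[Si](CC)(CC)CC)C(C)(C)/C=C/B2OC(C)(C)C(C)(C)O2)N3[C@H](Cc4ccccc4)COC3=O | intermediate
10 | (2S,3S,5E)-2-(benzyloxy)-4,4-dimethyl-6-(4,4,5,5-tetramethyl-1,3,2-dioxaborolan-2-yl)-3-(triethylsilyloxy)hex-5-en-1-ol | OC[C@H](OCc1ccccc1)[C@@H](O[Si](CC)(CC)CC)C(C)(C)/C=C/B2OC(C)(C)C(C)(C)O2 | intermediate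
11 | (2R,3S,5E)-2-(benzyloxy)-4,4-dimethyl-6-(4,4,5,5-tetramethyl-1,3,2-dioxaborolan-2-yl)-3-(triethylsilyloxy)hex-5-enal | O=C[C@H](OCc1ccccc1)[C@@H](O[Si](CC)(CC)CC)C(C)(C)/C=C/B2OC(C)(C)C(C)(C)O2 | intermediate
12 | cyclopent-2-en-1-one | O=C1C=CCC1 | starting material
13 | 5-[(1S,2S,3S,5E)-2-(benzyloxy)-1-hydroxy-4,4-dimethyl-6-(pinacolboryl)-3-(triethylsilyloxy)hex-5-en-1-yl]cyclopent-2-en-1-one, both epimers at ring C-5 | O=C1C=CCC1[C@H](O)[C@H](OCc2ccccc2)[C@@H](O[Si](CC)(CC)CC)C(C)(C)/C=C/B3OC(C)(C)C(C)(C)O3 | intermediate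
14 | (5S)-5-[(1S,2S,3S,5E)-2-(benzyloxy)-1-hydroxy-4,4-dimethyl-6-(pinacolboryl)-3-(triethylsilyloxy)hex-5-en-1-yl]-5-methylcyclopent-2-en-1-one (methyl anti to the carbinol OH) | O=C1C=CC[C@@]1(C)[C@H](O)[C@H](OCc2ccccc2)[C@@H](O[Si](CC)(CC)CC)C(C)(C)/C=C/B3OC(C)(C)C(C)(C)O3 | intermediate
15 | tert-butyldimethylsilyl ether of 14 at the carbinol (future C3–O) | O=C1C=CC[C@@]1(C)[C@H](O[Si](C)(C)C(C)(C)C)[C@H](OCc2ccccc2)[C@@H](O[Si](CC)(CC)CC)C(C)(C)/C=C/B3OC(C)(C)C(C)(C)O3 | intermediate
16 | 1-(trimethylsilyloxy)-5-methyl-5-(side chain of 15)cyclopenta-1,3-diene | C[Si](C)(C)OC1=CC=C[C@@]1(C)[C@H](O[Si](C)(C)C(C)(C)C)[C@H](OCc2ccccc2)[C@@H](O[Si](CC)(CC)CC)C(C)(C)/C=C/B3OC(C)(C)C(C)(C)O3 | intermediate (not isolated)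
17 | norbornene adduct: bridgeheads C11 (OTMS) and C8, one-carbon bridge C2 (Me syn to C9=C10), C1 with endo Bpin, C7 joined exo to C6; seven-membered ring C2–C3(OTBS)–C4(OBn)–C5(OTES)–C6(Me2)–C7–C8 | CC[Si](CC)(CC)O[C@@H]1[C@@H](OCc4ccccc4)[C@@H](O[Si](C)(C)C(C)(C)C)[C@]2(C)[C@@H]3[C@@H]([C@@H](B5OC(C)(C)C(C)(C)O5)[C@@]2(O[Si](C)(C)C)C=C3)C1(C)C | intermediate
18 | as 17 with endo C1–OH in place of Bpin (C11–OTMS kept) | CC[Si](CC)(CC)O[C@@H]1[C@@H](OCc4ccccc4)[C@@H](O[Si](C)(C)C(C)(C)C)[C@]2(C)[C@@H]3[C@@H]([C@@H](O)[C@@]2(O[Si](C)(C)C)C=C3)C1(C)C | intermediate (not isolated)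
19 | as 18 with free bridgehead C11–OH (C1-endo, C11 diol) | CC[Si](CC)(CC)O[C@@H]1[C@@H](OCc4ccccc4)[C@@H](O[Si](C)(C)C(C)(C)C)[C@]2(C)[C@@H]3[C@@H]([C@@H](O)[C@@]2(O)C=C3)C1(C)C | intermediate
20 | C1-endo methanesulfonate of 19 | CC[Si](CC)(CC)O[C@@H]1[C@@H](OCc4ccccc4)[C@@H](O[Si](C)(C)C(C)(C)C)[C@]2(C)[C@@H]3[C@@H]([C@@H](OS(C)(=O)=O)[C@@]2(O)C=C3)C1(C)C | intermediate
21 | 4-(benzyloxy)-3-(tert-butyldimethylsilyloxy)-2,6,6-trimethyl-5-(triethylsilyloxy)tricyclo[5.4.0.0^2,8]undec-9-en-11-one (3-O and 4-O on the C1 side, 5-O on the C8 side of the seven-membered ring) | CC[Si](CC)(CC)O[C@@H]1[C@@H](OCc4ccccc4)[C@@H](O[Si](C)(C)C(C)(C)C)[C@]2(C)[C@@H]3[C@@H]([C@H]2C(=O)C=C3)C1(C)C | intermediate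
22 | 9-methyl-9,10-dihydro derivative of 21 (9-Me toward C7, anti to C2) | CC[Si](CC)(CC)O[C@@H]1[C@@H](OCc4ccccc4)[C@@H](O[Si](C)(C)C(C)(C)C)[C@]2(C)[C@@H]3[C@@H]([C@H]2C(=O)C[C@H]3C)C1(C)C | intermediate
23 | 4-hydroxy analogue of 22 (benzyl removed) | CC[Si](CC)(CC)O[C@@H]1[C@@H](O)[C@@H](O[Si](C)(C)C(C)(C)C)[C@]2(C)[C@@H]3[C@@H]([C@H]2C(=O)C[C@H]3C)C1(C)C | intermediate
24 | (R)-2-methylbutanoic acid | CC[C@@H](C)C(=O)O | starting material
25 | 4-O-[(R)-2-methylbutanoyl] ester of 23 | CC[Si](CC)(CC)O[C@@H]1[C@@H](OC(=O)[C@H](C)CC)[C@@H](O[Si](C)(C)C(C)(C)C)[C@]2(C)[C@@H]3[C@@H]([C@H]2C(=O)C[C@H]3C)C1(C)C | intermediate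
26 | 5-hydroxy analogue of 25 (TES removed) | O[C@@H]1[C@@H](OC(=O)[C@H](C)CC)[C@@H](O[Si](C)(C)C(C)(C)C)[C@]2(C)[C@@H]3[C@@H]([C@H]2C(=O)C[C@H]3C)C1(C)C | intermediate
27 | angelic acid, (Z)-2-methylbut-2-enoic acid | C/C=C(/C)C(=O)O | starting material
28 | (Z)-2-methylbut-2-enoic 2,4,6-trichlorobenzoic anhydride | C/C=C(/C)C(=O)OC(=O)c1c(Cl)cc(Cl)cc1Cl | intermediate (not isolated)
29 | 3-O-tert-butyldimethylsilyl ether of the target | C/C=C(/C)C(=O)O[C@@H]1[C@@H](OC(=O)[C@H](C)CC)[C@@H](O[Si](C)(C)C(C)(C)C)[C@]2(C)[C@@H]3[C@@H]([C@H]2C(=O)C[C@H]3C)C1(C)C | intermediate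
30 | CNP0206299.1: 3-hydroxy-2,6,6,9-tetramethyl-4-[(R)-2-methylbutanoyloxy]-11-oxotricyclo[5.4.0.0^2,8]undec-5-yl (Z)-2-methylbut-2-enoate (3-OH and 4-acyloxy cis, 5-angeloyloxy trans to them) | C/C=C(/C)C(=O)O[C@@H]1[C@@H](OC(=O)[C@H](C)CC)[C@@H](O)[C@]2(C)[C@@H]3[C@@H]([C@H]2C(=O)C[C@H]3C)C1(C)C | target

Total step count: 21. Longest linear sequence: 20 steps (1 to 30; step 3 is the only side branch).

Steps most likely to fail

1. Step 15 (proposed new method). What may go wrong: ionisation to a norbornyl cation followed by Wagner–Meerwein shift of the vinylic C10, fragmentation of the alkoxide by retro-[4+2], or no closure of the strained four-membered ring. The fallback uses the Tiffeneau–Demjanov-type nitrosative semipinacol, with N2 as the nucleofuge. It sets out from 17: stereoretentive amination of the secondary boronate (MeONH2, n-BuLi, THF, −78 to 60 °C) gives the endo amine F1; K2CO3 in MeOH removes the bridgehead TMS group to give the amino alcohol F2; NaNO2 in aqueous AcOH/THF at 0 °C forms the endo diazonium ion, whose loss of N2 with anti migration of C2 should give the enone, so the route is rejoined at 21.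

2. Step 12. What may go wrong: slow cycloaddition of the weakly activated alkenylboronate, which leaves time for decomposition or dimerisation of the silyloxydiene, or bond formation to the wrong diene terminus. The fallback changes the dienophile and sets out from 15: ipso-nitration of the alkenylboronate (radical nitro-deborylation, for example Fe(NO3)3·9H2O/TEMPO) gives the (E)-nitroalkene F3; TMSOTf/Et3N gives the nitro dienol ether F4, which should cyclise at or below room temperature, with a much lower LUMO and the same ortho and endo sense, to the nitro cycloadduct F5; Zn dust in AcOH reduces the nitro group and strips the TMS ether to give the amino alcohol F2, and the nitrosation described under point 1 brings the route back at 21.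

3. Step 10. What may go wrong: retro-aldol cleavage of the ketone dianion, competing γ-deprotonation or O-methylation, and eroded facial selectivity at the new quaternary carbon. The fallback moves the methylation to the β-hydroxy ester, the textbook substrate, and builds the cyclopentenone afterwards. It sets out from 11: aldol addition of the lithium enolate of methyl pent-4-enoate (LDA, THF, −78 °C) gives the β-hydroxy ester F6; Fráter–Seebach methylation of its dianion (LDA 2.2 equiv, MeI, THF/DMPU) gives the α-methyl ester F7; TBSOTf/2,6-lutidine gives the silyl ether F8; Me(MeO)NH·HCl/i-PrMgCl gives the Weinreb amide F9; vinylmagnesium bromide gives the dienone F10; ring-closing metathesis (Grubbs second-generation catalyst, CH2Cl2, 40 °C) closes the cyclopentenone, so the route is rejoined at 15.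

Further compounds
F1 | step 15 | endo C1 amine with bridgehead C11–OTMS (Bpin of 17 replaced by NH2) | CC[Si](CC)(CC)O[C@@H]1[C@@H](OCc4ccccc4)[C@@H](O[Si](C)(C)C(C)(C)C)[C@]2(C)[C@@H]3[C@@H]([C@@H](N)[C@@]2(O[Si](C)(C)C)C=C3)C1(C)C
F2 | step 15 | endo C1 amine with free bridgehead C11–OH | CC[Si](CC)(CC)O[C@@H]1[C@@H](OCc4ccccc4)[C@@H](O[Si](C)(C)C(C)(C)C)[C@]2(C)[C@@H]3[C@@H]([C@@H](N)[C@@]2(O)C=C3)C1(C)C
F3 | step 12 | (E)-nitroalkene analogue of 15 (NO2 in place of Bpin) | O=C1C=CC[C@@]1(C)[C@H](O[Si](C)(C)C(C)(C)C)[C@H](OCc2ccccc2)[C@@H](O[Si](CC)(CC)CC)C(C)(C)/C=C/[N+](=O)[O-]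
F4 | step 12 | TMS dienol ether of F3 | C[Si](C)(C)OC1=CC=C[C@@]1(C)[C@H](O[Si](C)(C)C(C)(C)C)[C@H](OCc2ccccc2)[C@@H](O[Si](CC)(CC)CC)C(C)(C)/C=C/[N+](=O)[O-]
F5 | step 12 | norbornene adduct with endo C1–NO2 and C11–OTMS | CC[Si](CC)(CC)O[C@@H]1[C@@H](OCc4ccccc4)[C@@H](O[Si](C)(C)C(C)(C)C)[C@]2(C)[C@@H]3[C@@H]([C@@H]([N+](=O)[O-])[C@@]2(O[Si](C)(C)C)C=C3)C1(C)C
F6 | step 10 | methyl 2-allyl-3-hydroxy ester from 11 (C-2 epimers, 3,4-anti) | COC(=O)C(CC=C)[C@H](O)[C@H](OCc1ccccc1)[C@@H](O[Si](CC)(CC)CC)C(C)(C)/C=C/B2OC(C)(C)C(C)(C)O2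
F7 | step 10 | methyl 2-allyl-2-methyl-3-hydroxy ester (methyl anti to OH) | COC(=O)[C@@](C)(CC=C)[C@H](O)[C@H](OCc1ccccc1)[C@@H](O[Si](CC)(CC)CC)C(C)(C)/C=C/B2OC(C)(C)C(C)(C)O2
F8 | step 10 | 3-O-TBS ether of F7 | COC(=O)[C@@](C)(CC=C)[C@H](O[Si](C)(C)C(C)(C)C)[C@H](OCc1ccccc1)[C@@H](O[Si](CC)(CC)CC)C(C)(C)/C=C/B2OC(C)(C)C(C)(C)O2
F9 | step 10 | N-methoxy-N-methyl amide from F8 | CON(C)C(=O)[C@@](C)(CC=C)[C@H](O[Si](C)(C)C(C)(C)C)[C@H](OCc1ccccc1)[C@@H](O[Si](CC)(CC)CC)C(C)(C)/C=C/B2OC(C)(C)C(C)(C)O2
F10 | step 10 | vinyl ketone (4-allyl-4-methyl dienone) from F9 | C=CC(=O)[C@@](C)(CC=C)[C@H](O[Si](C)(C)C(C)(C)C)[C@H](OCc1ccccc1)[C@@H](O[Si](CC)(CC)CC)C(C)(C)/C=C/B2OC(C)(C)C(C)(C)O2
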